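Positions are numbered as in the fatty acid chain: C1 is the ester carbon and C18 the chain end. The ring is C9–C13.

## Retrosynthetic overview
1. Target 11 ⇒ linear C18 keto-enynol 8, which is an isomer of 11. The C9–C13 bond comes from conrotatory 4π closure of a 2-oxidopentadienyl cation, the synthetic counterpart of a ring-opened allene oxide, carried as a vanadium allenolate.
2. 8 ⇒ (E)-pent-2-enal 7 + bromo enynone 6. The C13–C14 bond comes from catalytic asymmetric alkynylation, which sets C14, the only stereocentre brought in from outside.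
3. 6 ⇒ silyl diynone 3 by conjugate addition of HBr (C11–Br, C10–H). 3 ⇒ acid chloride 1 + bis-silyl butadiyne 2 by C9–C10 acylation.
4. There is one ring and it forms in the last step. C9 (S) and the 13Z alkene are set together by a relay from the C14 centre to the allene axis to the C9 centre. 15E comes from 7.

Assumption: (R,R)-ProPhenol is taken to give the 14S carbinol and the C9 oxygen is taken to rotate outward in the ring closure; if either sense proves opposite, the mirror-image ligand (also commercial) is used in step 4 and nothing else changes.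

## Route

Step 1
Reactants: 1 methyl 9-chloro-9-oxononanoate; 2 1,4-bis(trimethylsilyl)buta-1,3-diyne
Product: 3 methyl 9-oxo-13-(trimethylsilyl)trideca-10,12-diynoate
Conditions: AlCl3 (2.2 equiv), CH2Cl2, 0 °C; ice/1 M HCl
Reagents that add atoms: none
Why: Friedel–Crafts-type acyldesilylation, in which the β-silyl-stabilised vinyl cation loses Me3Si+ and the first acyl group deactivates the diyne so that only one end reacts; no stereocentre is formed.

Step 2
Reactants: 3 methyl 9-oxo-13-(trimethylsilyl)trideca-10,12-diynoate
Product: 5 methyl (10E)-11-bromo-9-oxo-13-(trimethylsilyl)tridec-10-en-12-ynoate, via (10Z)-bromo enynone 4 (not isolated)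
Conditions: LiBr (1.5 equiv), AcOH (5 equiv), MeCN, 25 °C, 2 h, then 70 °C, 12 h
Reagents that add atoms: lithium bromide [Li+].[Br-]
Why: Michael-type hydrobromination of an ynone, in which bromide attacks C11 (β to the ketone, with Me3Si blocking the δ-carbon C13) and anti protonation gives 4, which reversible bromide addition–elimination at 70 °C converts into the more stable 10E isomer 5, where the slim alkynyl group rather than bromine lies cis to the acyl group, as the ring closure needs.

Step 3
Reactants: 5 methyl (10E)-11-bromo-9-oxo-13-(trimethylsilyl)tridec-10-en-12-ynoate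
Product: 6 methyl (10E)-11-bromo-9-oxotridec-10-en-12-ynoate
Conditions: TBAF (1.05 equiv), AcOH (1.2 equiv), THF, −40 °C, 15 min
Reagents that add atoms: none
Why: Fluoride-induced protodesilylation of an electron-poor alkynylsilane is complete in minutes at low temperature, and the acetic acid buffer keeps fluoride from substituting the vinylogous acyl bromide or isomerising C10=C11.

Step 4
Reactants: 6 methyl (10E)-11-bromo-9-oxotridec-10-en-12-ynoate; 7 (E)-pent-2-enal
Product: 8 methyl (10E,14S,15E)-11-bromo-14-hydroxy-9-oxooctadeca-10,15-dien-12-ynoate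
Conditions: (R,R)-ProPhenol (20 mol %), Me2Zn (2.5 equiv), Ph3PO (40 mol %), toluene, 0 °C; then pH 7 buffer
Reagents that add atoms: none
Why: Catalytic asymmetric alkynylation of an aldehyde (dinuclear zinc–ProPhenol catalysis), which works best for this pairing of an electron-poor terminal alkyne and an α,β-unsaturated aldehyde; the chiral zinc pocket selects one aldehyde face and sets C14 as S, and copper-free Me2Zn leaves the ketone, ester and vinyl bromide untouched.

Step 5
Reactants: 8 methyl (10E,14S,15E)-11-bromo-14-hydroxy-9-oxooctadeca-10,15-dien-12-ynoate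
Product: 11 methyl 8-[(1S,5Z)-3-bromo-1-hydroxy-4-oxo-5-[(2E)-pent-2-en-1-ylidene]cyclopent-2-en-1-yl]octanoate (target), via propargyl vanadate 9 (not isolated), via vanadium allenolate 10 (not isolated)
Conditions: VO(OSiPh3)3 (10 mol %), 4 Å MS, ClCH2CH2Cl, 70 °C
Reagents that add atoms: none
Why: Proposed new method: ligand exchange gives 9, whose suprafacial [3,3] oxo shift (the first half of a vanadium Meyer–Schuster rearrangement) moves oxygen from C14 to C12 and turns the 14S centre into the aS axis of 10, an O-metallated 2-oxidopentadienyl cation spanning C9–C13 that should close C9–C13 by conrotatory 4π electrocyclisation faster than it is protonated, because the ketone is held cis and conjugated and cumulene strain is released; the butenyl group on C14 turns outward (13Z), the C9 oxygen turns outward as in Piancatelli closures (9S), and alkoxide exchange with 8 releases 11; the closest known reaction types are the Z-selective vanadium-catalysed propargyl alcohol/aldehyde aldol addition, the allenyl ether Nazarov cyclisation with axial-to-central chirality transfer, and the 4π step of the Piancatelli rearrangement.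

## Compound list
1 | methyl 9-chloro-9-oxononanoate | COC(=O)CCCCCCCC(Cl)=O | starting material
2 | 1,4-bis(trimethylsilyl)buta-1,3-diyne | C[Si](C)(C)C#CC#C[Si](C)(C)C | starting material
3 | methyl 9-oxo-13-(trimethylsilyl)trideca-10,12-diynoate | COC(=O)CCCCCCCC(=O)C#CC#C[Si](C)(C)C | intermediate
4 | methyl (10Z)-11-bromo-9-oxo-13-(trimethylsilyl)tridec-10-en-12-ynoate (Br cis to acyl; not isolated) | COC(=O)CCCCCCCC(=O)/C=C(\Br)C#C[Si](C)(C)C | intermediate
5 | methyl (10E)-11-bromo-9-oxo-13-(trimethylsilyl)tridec-10-en-12-ynoate (alkynyl cis to acyl) | COC(=O)CCCCCCCC(=O)/C=C(/Br)C#C[Si](C)(C)C | intermediate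
6 | methyl (10E)-11-bromo-9-oxotridec-10-en-12-ynoate | COC(=O)CCCCCCCC(=O)/C=C(/Br)C#C | intermediate
7 | (E)-pent-2-enal | CC/C=C/C=O | starting material
8 | methyl (10E,14S,15E)-11-bromo-14-hydroxy-9-oxooctadeca-10,15-dien-12-ynoate | CC/C=C/[C@H](O)C#C/C(Br)=C\C(=O)CCCCCCCC(=O)OC | intermediate
9 | oxobis(triphenylsiloxy)vanadium(V) C14-alkoxide of 8 (14S; not isolated) | CC/C=C/[C@H](O[V](=O)(O[Si](c1ccccc1)(c1ccccc1)c1ccccc1)O[Si](c1ccccc1)(c1ccccc1)c1ccccc1)C#C/C(Br)=C\C(=O)CCCCCCCC(=O)OC | intermediate
10 | (aS)-allenolate: oxobis(triphenylsiloxy)vanadium(V) bound to O on C12 of the C12=C13=C14 allene, 10E, 15E (not isolated) | CC/C=C/C([H])=[C@]=C(O[V](=O)(O[Si](c1ccccc1)(c1ccccc1)c1ccccc1)O[Si](c1ccccc1)(c1ccccc1)c1ccccc1)/C(Br)=C\C(=O)CCCCCCCC(=O)OC | intermediate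
11 | methyl 8-[(1S,5Z)-3-bromo-1-hydroxy-4-oxo-5-[(2E)-pent-2-en-1-ylidene]cyclopent-2-en-1-yl]octanoate | CC/C=C/C=C1\C(=O)C(Br)=C[C@@]1(O)CCCCCCCC(=O)OC | target

## Step count and risks
Total steps: 5. Longest linear sequence: 5 (1 → 3 → 5 → 6 → 8 → 11).

**Most likely to fail, first: step 5.**
- Allenolate 10 may be protonated before it closes, which is the ordinary Meyer–Schuster outcome.
- The cis keto-enyne may close through oxygen to a furan.
- Imperfect inside/outside selection at C9 would erode the ee.

The fallback sets out from 8 and comes back at 11. It moves control of C9 from the chirality relay to a catalyst.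
- The same vanadate catalyst with one equivalent of benzoic acid as proton shuttle is used on purpose to give the kinetic (13Z)-dienedione F1.
- F1 equilibrates by oxa-6π closure with the monocyclic 2H-pyran F2.
- The enol ether carbon C13 of F2 closes onto the C9 ketone activated by a chiral BINOL-derived N-triflyl phosphoramide (5–10 mol %, toluene, 0–25 °C). This is a Piancatelli-type 4π closure inside a chiral ion pair.
- Loss of H13 gives the fused 2H-pyran F3.
- Retro-6π opening of F3 can only give the 13Z alkene and turns the ethyl group outward (15E), which gives 11.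

**Second: step 2.**
- The E/Z equilibrium may be less favourable than argued.
- Some δ-attack of bromide may occur.
- Long heating may damage 5.

The fallback sets out from 1 and comes back at 5. It replaces equilibration with a stereospecific coupling.
- 1 is acylated onto bis(trimethylsilyl)acetylene (AlCl3) to give the silyl ynone F4.
- NBS with catalytic AgNO3 gives the bromo ynone F5.
- Anti hydroiodination (NaI, AcOH, 0 °C) gives the (10Z)-bromo iodo enone F6, with iodine cis to the acyl group.
- Sonogashira coupling with ethynyltrimethylsilane (PdCl2(PPh3)2, CuI, i-Pr2NEt, THF, 0 °C) takes place at C–I only and with retention, which gives 5.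

**Third: step 4.**
- The zinc Lewis acid may trigger oxygen attack of the cis ketone on the alkyne.
- The ee with this unusual alkyne may be moderate.

The fallback sets out from 6 and 7 and comes back at 8. It sets C14 by reduction instead of by C–C bond formation.
- Ligand-free addition (Me2Zn, toluene, 25 °C) gives the racemic carbinol F7.
- MnO2 gives the enynone F8.
- B-isopinocampheyl-9-BBN made from (−)-α-pinene reduces alkynyl ketones far faster than the C9 enone or the ester. It delivers hydride to one face and gives the 14S alcohol 8.

## Further compounds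
F1 | step 5 | methyl (10E,13Z,15E)-11-bromo-9,12-dioxooctadeca-10,13,15-trienoate | CC/C=C/C=C\C(=O)/C(Br)=C\C(=O)CCCCCCCC(=O)OC
F2 | step 5 | methyl (10E)-11-bromo-11-(2-ethyl-2H-pyran-6-yl)-9-oxoundec-10-enoate (racemic at the pyran C2) | CCC1C=CC=C(O1)/C(Br)=C\C(=O)CCCCCCCC(=O)OC
F3 | step 5 | fused 2-ethyl-2H-cyclopenta[b]pyran carrying Br at C11 and the 9S carbinol with the methyl octanoate chain | CCC1C=CC2=C(O1)C(Br)=C[C@@]2(O)CCCCCCCC(=O)OC
F4 | step 2 | methyl 9-oxo-11-(trimethylsilyl)undec-10-ynoate | COC(=O)CCCCCCCC(=O)C#C[Si](C)(C)C
F5 | step 2 | methyl 11-bromo-9-oxoundec-10-ynoate | COC(=O)CCCCCCCC(=O)C#CBr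
F6 | step 2 | methyl (10Z)-11-bromo-11-iodo-9-oxoundec-10-enoate | COC(=O)CCCCCCCC(=O)/C=C(\I)Br
F7 | step 4 | methyl (10E,15E)-11-bromo-14-hydroxy-9-oxooctadeca-10,15-dien-12-ynoate (racemic) | CC/C=C/C(O)C#C/C(Br)=C\C(=O)CCCCCCCC(=O)OC
F8 | step 4 | methyl (10E,15E)-11-bromo-9,14-dioxooctadeca-10,15-dien-12-ynoate | CC/C=C/C(=O)C#C/C(Br)=C\C(=O)CCCCCCCC(=O)OC
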